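**Retrosynthetic overview**

1. Target 29, (3R,5'R,6'R)-7,8-didehydro-5',6'-dihydro-β,β-carotene-3,5',6'-triol, is cut at C11=C12 and C11'=C12' (two Wittig reactions) into the acetylenic C15 phosphonium salt 16, the C10 dialdehyde 27 and the dihydroxy C15 phosphonium salt 26.
2. Salt 16: the C6–C7 bond comes from Sonogashira coupling of enol triflate 12 with enynol 13; 12 comes from (4R)-4-hydroxy-2,2-dimethylcyclohexanone 8 by C5 methylation and enol triflation.
3. Key disconnection: the C2–C3 bond of the hydroxylated ring. Ketone 8 is closed from the achiral, acyclic iodo keto aldehyde 7 by an enantioselective Co/Cr radical–polar crossover cyclisation (alkyl Nozaki–Hiyama–Kishi type) that joins two electrophilic carbons (C2–I and C3=O) and sets C3, the only stereocentre of that ring.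
4. Enabling feature: the quaternary gem-dimethyl carbon C1 between C2 and C6 of the cyclohexene ring. It makes C2 a neopentyl CH2 without β-hydrogens, shields the C6 carbonyl and folds the chain for six-ring closure.
5. Ring order: this cyclohexane ring is the only ring formed (step 5; its C5=C6 bond in step 8). The dihydroxy ring is bought as β-cyclocitral 17; its trans-5',6'-diol comes from Sharpless epoxidation and anti hydrolysis (steps 12 and 13).

Key step: step 5

Remark on the chemistry: carotenoid numbering is used in the explanations (ring C1 = CMe2, C2 = CH2, C3 = CHOH, C4 = CH2, C5 = methyl-bearing sp2 carbon, C6 = chain-bearing sp2 carbon; primes for the dihydroxy half). The chain is taken as all-E, as written in the target. The sense of induction of the chiral chromium catalyst in step 5 cannot be predicted with confidence; it is assumed that one test reaction identifies the ligand enantiomer that gives (4R)-8.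

**Route**

Step 1
Reactants: 1 methyl 2-methylpropanoate; 2 diiodomethane
Product: 3 methyl 3-iodo-2,2-dimethylpropanoate
Conditions: LDA (1.05 equiv), THF, −78 °C; then 2 (1.5 equiv), −78 °C → rt
Reagents that add atoms: none
Why: Ester enolate alkylation (SN2 on CH2I2) builds the quaternary C1 and attaches C2; the neopentyl iodide formed is inert to a second substitution.

Step 2
Reactants: 3 methyl 3-iodo-2,2-dimethylpropanoate
Product: 4 3-iodo-N-methoxy-N,2,2-trimethylpropanamide
Conditions: MeNH(OMe)·HCl (3 equiv), AlMe3 (3 equiv), CH2Cl2, 0 °C → reflux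
Reagents that add atoms: N,O-dimethylhydroxylamine hydrochloride, CNOC.Cl
Why: Aluminium amide aminolysis (Weinreb amide formation) is the variant that converts α-quaternary esters, and the aluminium amide does not touch the alkyl iodide.

Step 3
Reactants: 4 3-iodo-N-methoxy-N,2,2-trimethylpropanamide; 5 but-3-en-1-ylmagnesium bromide
Product: 6 1-iodo-2,2-dimethylhept-6-en-3-one
Conditions: 5 (1.5 equiv, 0.5 M in THF), THF, 0 °C → rt; aq. NH4Cl
Reagents that add atoms: none
Why: Weinreb ketone synthesis: the chelated tetrahedral intermediate stops the addition at the ketone, and a Grignard reagent neither exchanges with nor displaces a neopentyl iodide.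

Step 4
Reactants: 6 1-iodo-2,2-dimethylhept-6-en-3-one
Product: 7 6-iodo-5,5-dimethyl-4-oxohexanal
Conditions: O3, CH2Cl2, −78 °C (to first blue colour); then PPh3 (1.2 equiv), −78 °C → rt
Reagents that add atoms: ozone, [O-][O+]=O
Why: Ozonolysis with reductive work-up cleaves the terminal alkene much faster than ozone attacks a primary alkyl iodide and frees the 1,4-keto aldehyde under neutral conditions.

Step 5
Reactants: 7 6-iodo-5,5-dimethyl-4-oxohexanal
Product: 8 (4R)-4-hydroxy-2,2-dimethylcyclohexan-1-one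
Conditions: CrCl2 (30 mol%), chiral oxazoline–sulfonamide ligand (e.g. N-[2-(4-isopropyl-4,5-dihydrooxazol-2-yl)-6-methylphenyl]methanesulfonamide, one enantiomer, 33 mol%), proton sponge (33 mol%), cobalt(II) phthalocyanine (5 mol%), Mn powder (3 equiv), Cp2ZrCl2 (1.5 equiv), LiCl (2 equiv), MeCN, rt; 7 added by syringe pump over 12 h to the catalyst mixture (about 0.1 M in Cr); aq. Rochelle salt work-up
Reagents that add atoms: none
Why: Proposed new method: Co(I) formed from the phthalocyanine and Mn turns the neopentyl C2–I bond of 7 into the primary C2 radical, the chiral Cr(II) sulfonamide complex captures it as an alkylchromium(III) that adds to the C3 aldehyde bound to the same metal, and Cp2ZrCl2 takes over the alkoxide while Mn returns Cr(III) to Cr(II), so two electrophilic carbons (C–I and C=O) are joined by radical–polar crossover. The closest known reactions are the Co/Cr-mediated addition of primary alkyl iodides to aldehydes (alkyl Nozaki–Hiyama–Kishi reaction) and the catalytic enantioselective Nozaki–Hiyama–Kishi reactions with chromium oxazoline–sulfonamide complexes; a ring-closing enantioselective alkyl version is not established. The cyclohexane ring closes by 6-exo-trig addition of C2 to the aldehyde C=O. The C3 stereocentre is set by the chiral ligand on chromium, addition to the Si face of the aldehyde giving (R). The step needs aldehyde-over-ketone selectivity and chromium capture of the C2 radical that is faster than its 1,2-acyl (Dowd–Beckwith) shift, 1,5-hydrogen transfer and direct, non-selective radical addition to C=O: the quaternary C1 leaves C2 without β-hydrogens and shields the C6 ketone (attack there would only give a cyclopropanol), the gem-dimethyl group favours the folded chain (Thorpe–Ingold effect), and slow addition into a Cr(II)-rich solution keeps capture fast and the reaction intramolecular.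

Step 6
Reactants: 8 (4R)-4-hydroxy-2,2-dimethylcyclohexan-1-one
Product: 9 (4R)-2,2-dimethyl-4-(triethylsilyloxy)cyclohexan-1-one
Conditions: TESCl (1.2 equiv), imidazole (2.5 equiv), CH2Cl2, 0 °C → rt
Reagents that add atoms: chlorotriethylsilane, CC[Si](Cl)(CC)CC
Why: Standard silylation of a secondary alcohol; the TES ether survives the enolate and coupling steps and falls off in acidic methanol in step 10.

Step 7
Reactants: 9 (4R)-2,2-dimethyl-4-(triethylsilyloxy)cyclohexan-1-one; 10 iodomethane
Product: 11 (4R)-2,2,6-trimethyl-4-(triethylsilyloxy)cyclohexan-1-one (C6 epimers)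
Conditions: LDA (1.1 equiv), THF, −78 °C; then 10 (2 equiv), −78 → −20 °C
Reagents that add atoms: none
Why: Kinetic enolate alkylation at the only enolisable α-carbon (the other is quaternary); the new methyl-bearing centre is left as a mixture because it becomes sp2 in step 8.

Step 8
Reactants: 11 (4R)-2,2,6-trimethyl-4-(triethylsilyloxy)cyclohexan-1-one (C6 epimers)
Product: 12 (4R)-2,6,6-trimethyl-4-(triethylsilyloxy)cyclohex-1-en-1-yl trifluoromethanesulfonate
Conditions: LDA (1.3 equiv), THF, −78 → 0 °C; then PhNTf2 (1.4 equiv), 0 °C → rt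
Reagents that add atoms: N-phenylbis(trifluoromethanesulfonimide), O=S(=O)(N(c1ccccc1)S(=O)(=O)C(F)(F)F)C(F)(F)F
Why: Enol triflate formation: only one (tetrasubstituted) enolate can form, so O-sulfonylation should give the C5=C6 triflate as a single regioisomer and removes the C5 centre.

Step 9
Reactants: 12 (4R)-2,6,6-trimethyl-4-(triethylsilyloxy)cyclohex-1-en-1-yl trifluoromethanesulfonate; 13 (2E)-3-methylpent-2-en-4-yn-1-ol
Product: 14 (2E)-3-methyl-5-[(4R)-2,6,6-trimethyl-4-(triethylsilyloxy)cyclohex-1-en-1-yl]pent-2-en-4-yn-1-ol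
Conditions: Pd(PPh3)4 (5 mol%), CuI (10 mol%), iPr2NH (3 equiv), DMF (degassed), rt → 40 °C
Reagents that add atoms: none
Why: Sonogashira coupling of an enol triflate with a terminal alkyne forms the C6–C7 bond, keeps the (E)-geometry of 13 and tolerates the free primary alcohol.

Step 10
Reactants: 14 (2E)-3-methyl-5-[(4R)-2,6,6-trimethyl-4-(triethylsilyloxy)cyclohex-1-en-1-yl]pent-2-en-4-yn-1-ol
Product: 16 [(2E)-5-[(4R)-4-hydroxy-2,6,6-trimethylcyclohex-1-en-1-yl]-3-methylpent-2-en-4-yn-1-yl]triphenylphosphonium bromide, via desilylated enyne diol 15 (not isolated)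
Conditions: PPh3·HBr (1.2 equiv), MeOH, rt, 16 h; precipitation from EtOAc/Et2O
Reagents that add atoms: triphenylphosphine hydrobromide, Br.c1ccc(cc1)P(c1ccccc1)c1ccccc1
Why: Acidic methanol first cleaves the TES ether, then the primary allylic alcohol ionises and PPh3 attacks the unhindered terminus (classical allylic phosphonium salt formation); the secondary ring alcohol does not ionise.

Step 11
Reactants: 17 β-cyclocitral (2,6,6-trimethylcyclohex-1-ene-1-carbaldehyde)
Product: 18 β-cyclogeraniol [(2,6,6-trimethylcyclohex-1-en-1-yl)methanol]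
Conditions: NaBH4 (0.6 equiv), MeOH, 0 °C
Reagents that add atoms: none
Why: Borohydride 1,2-reduction of a hindered enal gives the allylic alcohol needed for directed epoxidation.

Step 12
Reactants: 18 β-cyclogeraniol [(2,6,6-trimethylcyclohex-1-en-1-yl)methanol]
Product: 19 [(1S,6S)-2,2,6-trimethyl-7-oxabicyclo[4.1.0]heptan-1-yl]methanol
Conditions: Ti(OiPr)4 (10 mol%), L-(+)-diethyl tartrate (13 mol%), t-BuOOH (2 equiv, in decane), 4 Å MS, CH2Cl2, −20 °C
Reagents that add atoms: tert-butyl hydroperoxide, CC(C)(C)OO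
Why: Sharpless asymmetric epoxidation: the titanium L-(+)-tartrate complex delivers oxygen to one face of the C5'=C6' bond of the allylic alcohol, setting both ring centres by reagent control with the C6'–O bond as in the target.

Step 13
Reactants: 19 [(1S,6S)-2,2,6-trimethyl-7-oxabicyclo[4.1.0]heptan-1-yl]methanol
Product: 20 (1S,2R)-1-(hydroxymethyl)-2,6,6-trimethylcyclohexane-1,2-diol
Conditions: HClO4 (5% aq., cat.), THF–H2O, 0 °C → rt
Reagents that add atoms: water, O
Why: Acid-catalysed epoxide hydrolysis: water attacks anti at the methyl-bearing C5' (the C6' cation is disfavoured by the CH2OH group and shielded by the gem-dimethyl carbon), so C5' is inverted, C6' is retained and the trans-diol results.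

Step 14
Reactants: 20 (1S,2R)-1-(hydroxymethyl)-2,6,6-trimethylcyclohexane-1,2-diol
Product: 21 (1R,2R)-1,2-dihydroxy-2,6,6-trimethylcyclohexane-1-carbaldehyde
Conditions: SO3·pyridine (3 equiv), DMSO, iPr2NEt (4 equiv), CH2Cl2, 0 °C; used crude
Reagents that add atoms: none
Why: Parikh–Doering oxidation converts only the primary alcohol, since the two tertiary alcohols cannot be oxidised and no diol-cleaving oxidant is present.

Step 15
Reactants: 21 (1R,2R)-1,2-dihydroxy-2,6,6-trimethylcyclohexane-1-carbaldehyde; 22 ethyl (2E)-4-(diethoxyphosphoryl)-3-methylbut-2-enoate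
Product: 23 ethyl (2E,4E)-5-[(1R,2R)-1,2-dihydroxy-2,6,6-trimethylcyclohexyl]-3-methylpenta-2,4-dienoate
Conditions: 22 (3 equiv), LiHMDS (3 equiv), THF–DMPU, −78 °C; then 21, −78 → 0 °C
Reagents that add atoms: none
Why: Vinylogous Horner–Wadsworth–Emmons olefination adds C7'–C11' in one step with (E)-selectivity at the new C7'=C8' bond and the 9'E geometry carried by the reagent; excess anion buffers the free hydroxyl groups.

Step 16
Reactants: 23 ethyl (2E,4E)-5-[(1R,2R)-1,2-dihydroxy-2,6,6-trimethylcyclohexyl]-3-methylpenta-2,4-dienoate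
Product: 24 (1R,2R)-1-[(1E,3E)-5-hydroxy-3-methylpenta-1,3-dien-1-yl]-2,6,6-trimethylcyclohexane-1,2-diol
Conditions: DIBAL-H (5 equiv), CH2Cl2, −78 °C; Rochelle salt work-up
Reagents that add atoms: none
Why: DIBAL-H reduces the dienoate by 1,2-addition to the allylic alcohol; the tertiary alkoxides formed in situ are inert.

Step 17
Reactants: 24 (1R,2R)-1-[(1E,3E)-5-hydroxy-3-methylpenta-1,3-dien-1-yl]-2,6,6-trimethylcyclohexane-1,2-diol
Product: 26 [(2E,4E)-5-[(1R,2R)-1,2-dihydroxy-2,6,6-trimethylcyclohexyl]-3-methylpenta-2,4-dien-1-yl]triphenylphosphonium bromide, via C15 allylic bromide 25 (not isolated)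
Conditions: CBr4 (1.2 equiv), PPh3 (2.5 equiv), CH2Cl2, −20 °C → rt, 12 h; precipitation with Et2O
Reagents that add atoms: carbon tetrabromide, BrC(Br)(Br)Br; triphenylphosphine, c1ccc(cc1)P(c1ccccc1)c1ccccc1
Why: Appel bromination is neutral and selective for the primary allylic alcohol over the two tertiary ones, and the excess PPh3 then quaternises the allylic bromide in the same flask.

Step 18
Reactants: 16 [(2E)-5-[(4R)-4-hydroxy-2,6,6-trimethylcyclohex-1-en-1-yl]-3-methylpent-2-en-4-yn-1-yl]triphenylphosphonium bromide; 27 (2E,4E,6E)-2,7-dimethylocta-2,4,6-trienedial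
Product: 28 (2E,4E,6E,8E,10E)-13-[(4R)-4-hydroxy-2,6,6-trimethylcyclohex-1-en-1-yl]-2,7,11-trimethyltrideca-2,4,6,8,10-pentaen-12-ynal
Conditions: 27 (3 equiv), NaOMe (1.2 equiv, 1 M in MeOH) added slowly, CH2Cl2, 0 °C → rt, dark; then EtOAc, 60 °C; chromatography
Reagents that add atoms: none
Why: Wittig reaction of the allylic ylide with an excess of the symmetric dialdehyde should stop at mono-olefination, and gentle warming without iodine should convert the sterically hindered 11Z isomer to 11E without promoting 9Z.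

Step 19
Reactants: 28 (2E,4E,6E,8E,10E)-13-[(4R)-4-hydroxy-2,6,6-trimethylcyclohex-1-en-1-yl]-2,7,11-trimethyltrideca-2,4,6,8,10-pentaen-12-ynal; 26 [(2E,4E)-5-[(1R,2R)-1,2-dihydroxy-2,6,6-trimethylcyclohexyl]-3-methylpenta-2,4-dien-1-yl]triphenylphosphonium bromide
Product: 29 (3R,5'R,6'R)-7,8-didehydro-5',6'-dihydro-β,β-carotene-3,5',6'-triol
Conditions: 26 (1.5 equiv), NaOMe (3 equiv), CH2Cl2–MeOH, rt, argon, dark; then EtOAc, 60 °C; chromatography and crystallisation
Reagents that add atoms: none
Why: Wittig reaction forms C11'=C12' under methoxide conditions that tolerate the three free hydroxyl groups, and the hindered 11'Z isomer should isomerise thermally to the all-E target; no stereocentre is touched.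

**Compound list**

1 | methyl 2-methylpropanoate | COC(=O)C(C)C | starting material
2 | diiodomethane | ICI | starting material
3 | methyl 3-iodo-2,2-dimethylpropanoate | COC(=O)C(C)(C)CI | intermediate
4 | 3-iodo-N-methoxy-N,2,2-trimethylpropanamide | CON(C)C(=O)C(C)(C)CI | intermediate
5 | but-3-en-1-ylmagnesium bromide | C=CCC[Mg]Br | starting material
6 | 1-iodo-2,2-dimethylhept-6-en-3-one | C=CCCC(=O)C(C)(C)CI | intermediate
7 | 6-iodo-5,5-dimethyl-4-oxohexanal | O=CCCC(=O)C(C)(C)CI | intermediate
8 | (4R)-4-hydroxy-2,2-dimethylcyclohexan-1-one | CC1(C)C[C@H](O)CCC1=O | intermediate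
9 | (4R)-2,2-dimethyl-4-(triethylsilyloxy)cyclohexan-1-one | CC1(C)C[C@H](O[Si](CC)(CC)CC)CCC1=O | intermediate
10 | iodomethane | CI | starting material
11 | (4R)-2,2,6-trimethyl-4-(triethylsilyloxy)cyclohexan-1-one (C6 epimers) | CC1(C)C[C@H](O[Si](CC)(CC)CC)CC(C)C1=O | intermediate
12 | (4R)-2,6,6-trimethyl-4-(triethylsilyloxy)cyclohex-1-en-1-yl trifluoromethanesulfonate | CC1=C(OS(=O)(=O)C(F)(F)F)C(C)(C)C[C@H](O[Si](CC)(CC)CC)C1 | intermediate
13 | (2E)-3-methylpent-2-en-4-yn-1-ol | C#C/C(C)=C/CO | starting material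
14 | (2E)-3-methyl-5-[(4R)-2,6,6-trimethyl-4-(triethylsilyloxy)cyclohex-1-en-1-yl]pent-2-en-4-yn-1-ol | CC1=C(C#C/C(C)=C/CO)C(C)(C)C[C@H](O[Si](CC)(CC)CC)C1 | intermediate
15 | (1R)-4-[(3E)-5-hydroxy-3-methylpent-3-en-1-yn-1-yl]-3,5,5-trimethylcyclohex-3-en-1-ol | CC1=C(C#C/C(C)=C/CO)C(C)(C)C[C@H](O)C1 | intermediate
16 | [(2E)-5-[(4R)-4-hydroxy-2,6,6-trimethylcyclohex-1-en-1-yl]-3-methylpent-2-en-4-yn-1-yl]triphenylphosphonium bromide | CC1=C(C#C/C(C)=C/C[P+](c2ccccc2)(c2ccccc2)c2ccccc2)C(C)(C)C[C@H](O)C1.[Br-] | intermediate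
17 | β-cyclocitral (2,6,6-trimethylcyclohex-1-ene-1-carbaldehyde) | CC1=C(C=O)C(C)(C)CCC1 | starting material
18 | β-cyclogeraniol [(2,6,6-trimethylcyclohex-1-en-1-yl)methanol] | CC1=C(CO)C(C)(C)CCC1 | intermediate
19 | [(1S,6S)-2,2,6-trimethyl-7-oxabicyclo[4.1.0]heptan-1-yl]methanol | OC[C@]12O[C@@]1(C)CCCC2(C)C | intermediate
20 | (1S,2R)-1-(hydroxymethyl)-2,6,6-trimethylcyclohexane-1,2-diol | OC[C@@]1(O)C(C)(C)CCC[C@@]1(C)O | intermediate
21 | (1R,2R)-1,2-dihydroxy-2,6,6-trimethylcyclohexane-1-carbaldehyde | O=C[C@@]1(O)C(C)(C)CCC[C@@]1(C)O | intermediate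
22 | ethyl (2E)-4-(diethoxyphosphoryl)-3-methylbut-2-enoate | CCOC(=O)/C=C(C)/CP(=O)(OCC)OCC | starting material
23 | ethyl (2E,4E)-5-[(1R,2R)-1,2-dihydroxy-2,6,6-trimethylcyclohexyl]-3-methylpenta-2,4-dienoate | CCOC(=O)/C=C(C)/C=C/[C@@]1(O)C(C)(C)CCC[C@@]1(C)O | intermediate
24 | (1R,2R)-1-[(1E,3E)-5-hydroxy-3-methylpenta-1,3-dien-1-yl]-2,6,6-trimethylcyclohexane-1,2-diol | OC/C=C(C)/C=C/[C@@]1(O)C(C)(C)CCC[C@@]1(C)O | intermediate
25 | (1R,2R)-1-[(1E,3E)-5-bromo-3-methylpenta-1,3-dien-1-yl]-2,6,6-trimethylcyclohexane-1,2-diol | BrC/C=C(C)/C=C/[C@@]1(O)C(C)(C)CCC[C@@]1(C)O | intermediate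
26 | [(2E,4E)-5-[(1R,2R)-1,2-dihydroxy-2,6,6-trimethylcyclohexyl]-3-methylpenta-2,4-dien-1-yl]triphenylphosphonium bromide | c1ccc(cc1)[P+](c1ccccc1)(c1ccccc1)C/C=C(C)/C=C/[C@@]1(O)C(C)(C)CCC[C@@]1(C)O.[Br-] | intermediate
27 | (2E,4E,6E)-2,7-dimethylocta-2,4,6-trienedial | O=C/C(C)=C/C=C/C=C(C)/C=O | starting material
28 | (2E,4E,6E,8E,10E)-13-[(4R)-4-hydroxy-2,6,6-trimethylcyclohex-1-en-1-yl]-2,7,11-trimethyltrideca-2,4,6,8,10-pentaen-12-ynal | CC1=C(C#C/C(C)=C/C=C/C(C)=C/C=C/C=C(C)/C=O)C(C)(C)C[C@H](O)C1 | intermediate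
29 | (3R,5'R,6'R)-7,8-didehydro-5',6'-dihydro-β,β-carotene-3,5',6'-triol | CC1=C(C#C/C(C)=C/C=C/C(C)=C/C=C/C=C(C)/C=C/C=C(C)/C=C/[C@@]2(O)C(C)(C)CCC[C@@]2(C)O)C(C)(C)C[C@H](O)C1 | target

**Step count and risks**

Total step count: 19. Longest linear sequence: 12 steps (steps 1–10, 18, 19).

Steps most likely to fail:

1. Step 5 (Proposed new method). Capture of the C2 radical by chromium may be too slow compared with 1,2-acyl migration or direct radical addition to the carbonyl group, or the facial selectivity at the aldehyde may be poor, so that a ring isomer or material of low enantiomeric purity results. The fallback uses known chemistry and sets out from 7. The ring is closed without a chiral ligand by the Co/Cr-mediated coupling of primary alkyl iodides with aldehydes (CrCl2, 4 equiv, catalytic cobalt phthalocyanine, DMF, rt), which should give racemic 4-hydroxy-2,2-dimethylcyclohexan-1-one F1. Kinetic resolution with immobilised Candida antarctica lipase B and vinyl acetate in MTBE is expected, by the usual empirical rule for lipases, to acylate the (R)-alcohol to (1R)-3,3-dimethyl-4-oxocyclohexyl acetate F2. F2 is separated from the unreacted (S)-alcohol and methanolysed (K2CO3, MeOH); the route is rejoined at 8.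

2. Step 15. Under the basic olefination conditions the unprotected α,β-dihydroxy aldehyde may undergo retro-aldol cleavage or α-ketol rearrangement before it is olefinated. The fallback sets out from 20 and protects first. Persilylation (TMSOTf, 2,6-lutidine, CH2Cl2) gives the tris(trimethylsilyl) ether of 20 F3. Swern oxidation, which converts a primary trimethylsilyl ether directly into the aldehyde and leaves tertiary ones, gives (1R,2R)-2,6,6-trimethyl-1,2-bis(trimethylsilyloxy)cyclohexane-1-carbaldehyde F4. Olefination with 22 under the conditions of step 15 gives ethyl (2E,4E)-3-methyl-5-[(1R,2R)-2,6,6-trimethyl-1,2-bis(trimethylsilyloxy)cyclohexyl]penta-2,4-dienoate F5. K2CO3 in MeOH removes the silyl groups; the route is rejoined at 23.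

3. Step 17. The tertiary allylic C6' hydroxyl may ionise or be lost by dehydration during bromination and salt formation, and the derived ylide may expel hydroxide in step 19. The fallback reverses the roles of the two partners in the last olefination and sets out from 24 and 28. Alcohol 24 is oxidised with MnO2 (CH2Cl2, rt) to (2E,4E)-5-[(1R,2R)-1,2-dihydroxy-2,6,6-trimethylcyclohexyl]-3-methylpenta-2,4-dienal F6. Aldehyde 28 is reduced (NaBH4, MeOH, 0 °C) to (3R)-7,8-didehydro-12'-apo-β-carotene-3,12'-diol F7, which PPh3·HBr in MeOH converts into [(3R)-3-hydroxy-7,8-didehydro-12'-apo-β-caroten-12'-yl]triphenylphosphonium bromide F8. Wittig reaction of F8 with F6 (NaOMe, CH2Cl2–MeOH) forms the same C11'=C12' bond; the route is rejoined at 29.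

Further compounds
F1 | step 5 | racemic 4-hydroxy-2,2-dimethylcyclohexan-1-one | CC1(C)CC(O)CCC1=O
F2 | step 5 | (1R)-3,3-dimethyl-4-oxocyclohexyl acetate | CC1(C)C[C@H](OC(C)=O)CCC1=O
F3 | step 15 | tris(trimethylsilyl) ether of 20 | C[Si](C)(C)OC[C@@]1(O[Si](C)(C)C)C(C)(C)CCC[C@@]1(C)O[Si](C)(C)C
F4 | step 15 | (1R,2R)-2,6,6-trimethyl-1,2-bis(trimethylsilyloxy)cyclohexane-1-carbaldehyde | O=C[C@@]1(O[Si](C)(C)C)C(C)(C)CCC[C@@]1(C)O[Si](C)(C)C
F5 | step 15 | ethyl (2E,4E)-3-methyl-5-[(1R,2R)-2,6,6-trimethyl-1,2-bis(trimethylsilyloxy)cyclohexyl]penta-2,4-dienoate | CCOC(=O)/C=C(C)/C=C/[C@@]1(O[Si](C)(C)C)C(C)(C)CCC[C@@]1(C)O[Si](C)(C)C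
F6 | step 17 | (2E,4E)-5-[(1R,2R)-1,2-dihydroxy-2,6,6-trimethylcyclohexyl]-3-methylpenta-2,4-dienal | O=C/C=C(C)/C=C/[C@@]1(O)C(C)(C)CCC[C@@]1(C)O
F7 | step 17 | (3R)-7,8-didehydro-12'-apo-β-carotene-3,12'-diol | CC1=C(C#C/C(C)=C/C=C/C(C)=C/C=C/C=C(C)/CO)C(C)(C)C[C@H](O)C1
F8 | step 17 | [(3R)-3-hydroxy-7,8-didehydro-12'-apo-β-caroten-12'-yl]triphenylphosphonium bromide | CC1=C(C#C/C(C)=C/C=C/C(C)=C/C=C/C=C(C)/C[P+](c2ccccc2)(c2ccccc2)c2ccccc2)C(C)(C)C[C@H](O)C1.[Br-]
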